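**Retrosynthetic overview**
1. Target 32 is cut into bromo-epoxide 18 (C17) and dienyl iodide 31 (C15). This C(sp3)–C(sp2) bond is closed last by a nickel-catalysed reductive radical coupling next to the intact oxirane.
2. Key step: both C–methyl stereocentres come from one racemic C2 α-chloroboronate 7 and one alkylzinc 6 (one batch, used twice) by nickel-catalysed enantioconvergent radical alkyl–alkyl coupling (antipodal ligands give 8 and 19). Zweifel olefination then attaches each 1,1-disubstituted alkene with retention.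
3. All E-trisubstituted C=C units come from Negishi carboalumination of terminal alkynes. The C5 spacer of 31 is added by a second radical alkyl–alkenyl coupling.
4. The only ring, the oxirane, is formed once (step 7) by hydroxyl-directed asymmetric epoxidation of homoallylic alcohol 16, after the left stereocentre is set and before fragment union.

Assumption: 5 and 7 are bought with their protecting groups in place (trimethylsilyl on the alkyne, pinacol on boron), and for each chiral ligand the enantiomer named is the one expected to give the stated configuration, to be confirmed on the first run (the antipode is equally available).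

**Step 1**
Reactants: 1 5-bromo-2-methylpent-2-ene
Product: 2 6-methylhept-5-en-1-yne
Conditions: LiC≡CH·H2NCH2CH2NH2 (1.3 equiv), DMSO, 15 °C → rt
Reagents that add atoms: lithium acetylide–ethylenediamine complex, [Li]C#C.NCCN
Why: SN2 alkylation of lithium acetylide by the primary bromide gives the terminal alkyne without touching the trisubstituted alkene, and no stereocentre is formed.

**Step 2**
Reactants: 2 6-methylhept-5-en-1-yne
Product: 4 2-bromo-6-methylhepta-1,5-diene, via bromoboration adduct 3 (not isolated)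
Conditions: B-bromo-9-BBN (1.1 equiv), CH2Cl2, 0 °C; AcOH, rt
Reagents that add atoms: B-bromo-9-borabicyclo[3.3.1]nonane, BrB1C2CCCC1CCC2
Why: Hara–Suzuki bromoboration adds B–Br syn and Markovnikov to the terminal alkyne only (alkenes are inert), and protodeboronation with acetic acid leaves the 2-bromo-1-alkene.

**Step 3**
Reactants: 5 (4-bromobut-1-yn-1-yl)trimethylsilane
Product: 6 [4-(trimethylsilyl)but-3-yn-1-yl]zinc bromide
Conditions: Zn dust (1.5 equiv), I2 (5 mol%), DMA, 70 °C; decant from excess zinc, titrate, keep under argon as a stock solution for steps 4 and 9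
Reagents that add atoms: zinc, [Zn]
Why: Direct oxidative insertion of iodine-activated zinc into the primary C–Br bond in a polar amide solvent gives the alkylzinc bromide, with the silylated alkyne inert and no stereocentre involved, and one batch supplies both enantioconvergent couplings.

**Step 4**
Reactants: 6 [4-(trimethylsilyl)but-3-yn-1-yl]zinc bromide; 7 rac-2-(1-chloroethyl)-4,4,5,5-tetramethyl-1,3,2-dioxaborolane
Product: 8 4,4,5,5-tetramethyl-2-[(2R)-6-(trimethylsilyl)hex-5-yn-2-yl]-1,3,2-dioxaborolane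
Conditions: 6 (1.6 equiv, DMA solution from step 3), NiBr2·diglyme (10 mol%), (R,R)-N,N′-dimethyl-1,2-diarylethane-1,2-diamine ligand (13 mol%), THF/DMA, 0 °C
Reagents that add atoms: none
Why: Fu-type nickel-catalysed enantioconvergent Negishi alkyl–alkyl coupling, in which the chiral nickel–diamine catalyst abstracts chlorine from either enantiomer of 7 to give a planar α-boryl radical that is captured by the alkylnickel formed from 6 and reductively eliminated under ligand control, so both enantiomers of 7 converge on the (R)-boronate (about 90% ee expected) in the bond-forming radical step.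

**Step 5**
Reactants: 8 4,4,5,5-tetramethyl-2-[(2R)-6-(trimethylsilyl)hex-5-yn-2-yl]-1,3,2-dioxaborolane; 4 2-bromo-6-methylhepta-1,5-diene
Product: 13 (5R)-5,10-dimethyl-6-methylideneundec-9-en-1-yne, via alkenyllithium 9 (not isolated), via boronate complex 10 (not isolated), via iodoboronate 11 (not isolated), via silyl enyne 12 (not isolated)
Conditions: 4, t-BuLi (2 equiv), Et2O, −78 °C; 8, THF, −78 °C; I2, −78 °C; NaOMe/MeOH, −78 → 0 °C; Na2S2O3 (removes excess I2); rt, 2 h
Reagents that add atoms: none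
Why: Zweifel olefination, in which iodine triggers a 1,2-metallate shift of the secondary alkyl group with retention at the stereocentre and methoxide-induced anti elimination gives the 1,1-disubstituted alkene, after which the same methoxide/methanol cleaves the alkynyl C–Si bond.

**Step 6**
Reactants: 13 (5R)-5,10-dimethyl-6-methylideneundec-9-en-1-yne
Product: 16 (3E,7R)-4,7,12-trimethyl-8-methylidenetrideca-3,11-dien-1-ol, via alkenylalane 14 (not isolated), via lithium alanate 15 (not isolated)
Conditions: AlMe3 (2 equiv), Cp2ZrCl2 (25 mol%), CH2Cl2, 0 °C → rt; evaporate; n-BuLi, THF/hexane, −78 °C; ethylene oxide, −78 °C → rt; H2O work-up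
Reagents that add atoms: trimethylaluminium, C[Al](C)C; ethylene oxide, C1CO1
Why: Negishi zirconium-catalysed carboalumination adds methyl and aluminium syn across the terminal alkyne (methyl to the internal carbon) to fix the E-trisubstituted alkene, and the derived alanate opens ethylene oxide with retention of geometry while the existing stereocentre is untouched.

**Step 7**
Reactants: 16 (3E,7R)-4,7,12-trimethyl-8-methylidenetrideca-3,11-dien-1-ol
Product: 17 2-[(2R,3R)-3-[(3R)-3,8-dimethyl-4-methylidenenon-7-en-1-yl]-3-methyloxiran-2-yl]ethan-1-ol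
Conditions: VO(OiPr)3 (2 mol%), (R,R)-cyclohexanediamine-derived bishydroxamic acid ligand (4 mol%), cumene hydroperoxide (1.5 equiv), toluene, 0 °C → rt
Reagents that add atoms: cumene hydroperoxide, CC(C)(OO)c1ccccc1
Why: Yamamoto vanadium–bishydroxamic acid asymmetric epoxidation of a homoallylic alcohol, in which the alkoxide-bound pentavalent vanadium peroxide delivers oxygen only to the proximal 3,4-alkene (precedented for (E)-4-methylalk-3-en-1-ols) and the ligand fixes the face, so syn addition to the E alkene sets both oxirane centres as (R,R).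

**Step 8**
Reactants: 17 2-[(2R,3R)-3-[(3R)-3,8-dimethyl-4-methylidenenon-7-en-1-yl]-3-methyloxiran-2-yl]ethan-1-ol
Product: 18 (2R,3R)-3-(2-bromoethyl)-2-[(3R)-3,8-dimethyl-4-methylidenenon-7-en-1-yl]-2-methyloxirane
Conditions: CBr4, PPh3, 2,6-lutidine, CH2Cl2, 0 °C
Reagents that add atoms: carbon tetrabromide, BrC(Br)(Br)Br
Why: Appel bromination converts the primary alcohol into the bromide by SN2 at a non-stereogenic carbon under buffered neutral conditions that leave the trisubstituted epoxide intact.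

**Step 9**
Reactants: 6 [4-(trimethylsilyl)but-3-yn-1-yl]zinc bromide; 7 rac-2-(1-chloroethyl)-4,4,5,5-tetramethyl-1,3,2-dioxaborolane
Product: 19 4,4,5,5-tetramethyl-2-[(2S)-6-(trimethylsilyl)hex-5-yn-2-yl]-1,3,2-dioxaborolane
Conditions: 6 (1.6 equiv, DMA solution from step 3), NiBr2·diglyme (10 mol%), (S,S)-N,N′-dimethyl-1,2-diarylethane-1,2-diamine ligand (13 mol%), THF/DMA, 0 °C
Reagents that add atoms: none
Why: The same Fu-type enantioconvergent radical Negishi coupling as in step 4, run with the antipodal ligand so that the α-boryl radical is captured from the opposite face and the (S)-boronate results.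

**Step 10**
Reactants: 19 4,4,5,5-tetramethyl-2-[(2S)-6-(trimethylsilyl)hex-5-yn-2-yl]-1,3,2-dioxaborolane; 20 2-bromoprop-1-ene
Product: 25 (5S)-5,6-dimethylhept-6-en-1-yne, via isopropenyllithium 21 (not isolated), via boronate complex 22 (not isolated), via iodoboronate 23 (not isolated), via silyl enyne 24 (not isolated)
Conditions: 20, t-BuLi (2 equiv), Et2O, −78 °C; 19, THF, −78 °C; I2, −78 °C; NaOMe/MeOH, −78 → 0 °C; Na2S2O3 (removes excess I2); rt, 2 h
Reagents that add atoms: none
Why: Zweifel olefination transfers the secondary alkyl group from boron to the isopropenyl carbon with retention, giving the (S)-configured isopropenyl-bearing centre, and methoxide then removes the alkynyl silyl group.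

**Step 11**
Reactants: 25 (5S)-5,6-dimethylhept-6-en-1-yne
Product: 27 (1E,5S)-1-iodo-2,5,6-trimethylhepta-1,6-diene, via alkenylalane 26 (not isolated)
Conditions: AlMe3 (2 equiv), Cp2ZrCl2 (25 mol%), CH2Cl2, 0 °C → rt; I2, THF, −30 → 0 °C
Reagents that add atoms: trimethylaluminium, C[Al](C)C; iodine, II
Why: Negishi carboalumination (syn, methyl to the internal carbon, alkyne far more reactive than the 1,1-disubstituted alkene) followed by iodinolysis with retention gives the E alkenyl iodide.

**Step 12**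
Reactants: 27 (1E,5S)-1-iodo-2,5,6-trimethylhepta-1,6-diene; 5 (4-bromobut-1-yn-1-yl)trimethylsilane
Product: 28 trimethyl[(5E,9S)-6,9,10-trimethylundeca-5,10-dien-1-yn-1-yl]silane
Conditions: NiBr2·glyme (10 mol%), 4,4′-di-tert-butyl-2,2′-bipyridine (10 mol%), Mn powder (2 equiv), NaI (25 mol%), DMA, rt; 5 (1.5 equiv)
Reagents that add atoms: none
Why: Nickel-catalysed reductive cross-electrophile coupling (Weix type), in which zerovalent nickel inserts into the C(sp2)–I bond, the primary alkyl radical formed from 5 by halogen abstraction is captured at nickel, and reductive elimination forms the C(sp3)–C(sp2) bond with retention of E geometry.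

**Step 13**
Reactants: 28 trimethyl[(5E,9S)-6,9,10-trimethylundeca-5,10-dien-1-yn-1-yl]silane
Product: 29 (5E,9S)-6,9,10-trimethylundeca-5,10-dien-1-yne
Conditions: K2CO3 (cat.), MeOH, rt
Reagents that add atoms: none
Why: Base-catalysed methanolysis of the alkynyl C–Si bond frees the terminal alkyne and affects nothing else.

**Step 14**
Reactants: 29 (5E,9S)-6,9,10-trimethylundeca-5,10-dien-1-yne
Product: 31 (1E,5E,9S)-1-iodo-2,6,9,10-tetramethylundeca-1,5,10-triene, via alkenylalane 30 (not isolated)
Conditions: AlMe3 (2 equiv), Cp2ZrCl2 (25 mol%), CH2Cl2, 0 °C → rt; I2, THF, −30 → 0 °C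
Reagents that add atoms: trimethylaluminium, C[Al](C)C; iodine, II
Why: A second Negishi carboalumination–iodinolysis builds the next E-trisubstituted alkene as its alkenyl iodide, with the existing alkenes and the stereocentre as spectators.

**Step 15**
Reactants: 18 (2R,3R)-3-(2-bromoethyl)-2-[(3R)-3,8-dimethyl-4-methylidenenon-7-en-1-yl]-2-methyloxirane; 31 (1E,5E,9S)-1-iodo-2,6,9,10-tetramethylundeca-1,5,10-triene
Product: 32 (2R,3R)-2-[(3R)-3,8-dimethyl-4-methylidenenon-7-en-1-yl]-2-methyl-3-[(3E,7E,11S)-4,8,11,12-tetramethyltrideca-3,7,12-trien-1-yl]oxirane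
Conditions: NiBr2·glyme (10 mol%), 4,4′-di-tert-butyl-2,2′-bipyridine (10 mol%), Mn powder (2 equiv), NaI (25 mol%), DMA, rt; 31 (1.3 equiv)
Reagents that add atoms: none
Why: Nickel-catalysed reductive cross-electrophile coupling joins the two halves; the primary radical from 18 is separated from the oxirane by a CH2 group, so it is not an oxiranylcarbinyl radical and cannot ring-open, the alkenyl iodide couples with retention of E geometry, and no stereocentre is touched.

**Compound list**
1 | 5-bromo-2-methylpent-2-ene | CC(C)=CCCBr | starting material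
2 | 6-methylhept-5-en-1-yne | C#CCCC=C(C)C | intermediate
3 | 9-[(1Z)-2-bromo-6-methylhepta-1,5-dien-1-yl]-9-borabicyclo[3.3.1]nonane | CC(C)=CCC/C(Br)=C/B1C2CCCC1CCC2 | intermediate
4 | 2-bromo-6-methylhepta-1,5-diene | C=C(Br)CCC=C(C)C | intermediate
5 | (4-bromobut-1-yn-1-yl)trimethylsilane | C[Si](C)(C)C#CCCBr | starting material
6 | [4-(trimethylsilyl)but-3-yn-1-yl]zinc bromide | C[Si](C)(C)C#CCC[Zn]Br | intermediate
7 | rac-2-(1-chloroethyl)-4,4,5,5-tetramethyl-1,3,2-dioxaborolane | CC(Cl)B1OC(C)(C)C(C)(C)O1 | starting material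
8 | 4,4,5,5-tetramethyl-2-[(2R)-6-(trimethylsilyl)hex-5-yn-2-yl]-1,3,2-dioxaborolane | C[Si](C)(C)C#CCC[C@@H](C)B1OC(C)(C)C(C)(C)O1 | intermediate
9 | (6-methylhepta-1,5-dien-2-yl)lithium | [Li]C(=C)CCC=C(C)C | intermediate
10 | lithium (6-methylhepta-1,5-dien-2-yl)[(2R)-6-(trimethylsilyl)hex-5-yn-2-yl](pinacolato)borate | [Li+].C=C(CCC=C(C)C)[B-]1([C@H](C)CCC#C[Si](C)(C)C)OC(C)(C)C(C)(C)O1 | intermediate
11 | 2-[(7R)-6-(iodomethyl)-2,7-dimethyl-11-(trimethylsilyl)undec-2-en-10-yn-6-yl]-4,4,5,5-tetramethyl-1,3,2-dioxaborolane (C6 epimers) | ICC(CCC=C(C)C)([C@H](C)CCC#C[Si](C)(C)C)B1OC(C)(C)C(C)(C)O1 | intermediate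
12 | trimethyl[(5R)-5,10-dimethyl-6-methylideneundec-9-en-1-yn-1-yl]silane | C=C(CCC=C(C)C)[C@H](C)CCC#C[Si](C)(C)C | intermediate
13 | (5R)-5,10-dimethyl-6-methylideneundec-9-en-1-yne | C=C(CCC=C(C)C)[C@H](C)CCC#C | intermediate
14 | dimethyl[(1E,5R)-2,5,10-trimethyl-6-methylideneundeca-1,9-dien-1-yl]alumane | C=C(CCC=C(C)C)[C@H](C)CC/C(C)=C/[Al](C)C | intermediate
15 | lithium butyl(dimethyl)[(1E,5R)-2,5,10-trimethyl-6-methylideneundeca-1,9-dien-1-yl]aluminate | [Li+].C=C(CCC=C(C)C)[C@H](C)CC/C(C)=C/[Al-](C)(C)CCCC | intermediate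
16 | (3E,7R)-4,7,12-trimethyl-8-methylidenetrideca-3,11-dien-1-ol | C=C(CCC=C(C)C)[C@H](C)CC/C(C)=C/CCO | intermediate
17 | 2-[(2R,3R)-3-[(3R)-3,8-dimethyl-4-methylidenenon-7-en-1-yl]-3-methyloxiran-2-yl]ethan-1-ol | C=C(CCC=C(C)C)[C@H](C)CC[C@@]1(C)O[C@@H]1CCO | intermediate
18 | (2R,3R)-3-(2-bromoethyl)-2-[(3R)-3,8-dimethyl-4-methylidenenon-7-en-1-yl]-2-methyloxirane | C=C(CCC=C(C)C)[C@H](C)CC[C@@]1(C)O[C@@H]1CCBr | intermediate
19 | 4,4,5,5-tetramethyl-2-[(2S)-6-(trimethylsilyl)hex-5-yn-2-yl]-1,3,2-dioxaborolane | C[Si](C)(C)C#CCC[C@H](C)B1OC(C)(C)C(C)(C)O1 | intermediate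
20 | 2-bromoprop-1-ene | CC(Br)=C | starting material
21 | prop-1-en-2-yllithium | [Li]C(C)=C | intermediate
22 | lithium (prop-1-en-2-yl)[(2S)-6-(trimethylsilyl)hex-5-yn-2-yl](pinacolato)borate | [Li+].C=C(C)[B-]1([C@@H](C)CCC#C[Si](C)(C)C)OC(C)(C)C(C)(C)O1 | intermediate
23 | 2-[(3S)-1-iodo-2,3-dimethyl-7-(trimethylsilyl)hept-6-yn-2-yl]-4,4,5,5-tetramethyl-1,3,2-dioxaborolane (C2 epimers) | ICC(C)([C@@H](C)CCC#C[Si](C)(C)C)B1OC(C)(C)C(C)(C)O1 | intermediate
24 | trimethyl[(5S)-5,6-dimethylhept-6-en-1-yn-1-yl]silane | C[Si](C)(C)C#CCC[C@H](C)C(=C)C | intermediate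
25 | (5S)-5,6-dimethylhept-6-en-1-yne | C#CCC[C@H](C)C(=C)C | intermediate
26 | dimethyl[(1E,5S)-2,5,6-trimethylhepta-1,6-dien-1-yl]alumane | C[Al](C)/C=C(\C)CC[C@H](C)C(=C)C | intermediate
27 | (1E,5S)-1-iodo-2,5,6-trimethylhepta-1,6-diene | I/C=C(\C)CC[C@H](C)C(=C)C | intermediate
28 | trimethyl[(5E,9S)-6,9,10-trimethylundeca-5,10-dien-1-yn-1-yl]silane | C[Si](C)(C)C#CCC/C=C(\C)CC[C@H](C)C(=C)C | intermediate
29 | (5E,9S)-6,9,10-trimethylundeca-5,10-dien-1-yne | C#CCC/C=C(\C)CC[C@H](C)C(=C)C | intermediate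
30 | dimethyl[(1E,5E,9S)-2,6,9,10-tetramethylundeca-1,5,10-trien-1-yl]alumane | C[Al](C)/C=C(\C)CC/C=C(\C)CC[C@H](C)C(=C)C | intermediate
31 | (1E,5E,9S)-1-iodo-2,6,9,10-tetramethylundeca-1,5,10-triene | I/C=C(\C)CC/C=C(\C)CC[C@H](C)C(=C)C | intermediate
32 | (2R,3R)-2-[(3R)-3,8-dimethyl-4-methylidenenon-7-en-1-yl]-2-methyl-3-[(3E,7E,11S)-4,8,11,12-tetramethyltrideca-3,7,12-trien-1-yl]oxirane | C=C(CCC=C(C)C)[C@H](C)CC[C@@]1(C)O[C@@H]1CC/C=C(\C)CC/C=C(\C)CC[C@H](C)C(=C)C | target

**Totals**
Total step count: 15. Longest linear sequence: 8 steps (5 → 6 → 19 → 25 → 27 → 28 → 29 → 31 → 32, steps 3, 9, 10, 11, 12, 13, 14 and 15). The chains 1 → 2 → 4 → 13 → 16 → 17 → 18 → 32 and 5 → 6 → 8 → 13 → 16 → 17 → 18 → 32 each take 7 steps.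

Stereochemical purity: the three catalyst-controlled steps (4, 7, 9) are each expected at about 90% ee or better, so 32 is obtained as the major stereoisomer, and the minor diastereomers (remote centres) will be hard to remove.

**Steps most likely to fail, with fallbacks**

Step 4 (the same reaction recurs in step 9). The ee of the radical coupling with the small methyl-bearing α-chloroboronate may fall short. The fallback sets out from 5 and replaces the radical coupling by a stereospecific 1,2-metallate rearrangement. Copper-catalysed borylation of 5 (CuI, PPh3, LiOMe, B2pin2, DMF, rt) gives 4,4,5,5-tetramethyl-2-[4-(trimethylsilyl)but-3-yn-1-yl]-1,3,2-dioxaborolane F1. Ethyl N,N-diisopropylcarbamate is deprotonated with s-BuLi/(−)-sparteine (Et2O, −78 °C) to (S)-1-lithioethyl N,N-diisopropylcarbamate F2, which adds to F1 with retention to give lithium [(1S)-1-(diisopropylcarbamoyloxy)ethyl][4-(trimethylsilyl)but-3-yn-1-yl](pinacolato)borate F3. Warming with MgBr2 makes the butynyl group migrate with inversion and expel the carbamate, which gives 8 (above 95% ee expected), and the route resumes at step 5.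

Step 7. The directed epoxidation may give insufficient ee, or the 3,4-epoxy alcohol 17 may cyclise to a tetrahydrofuranol under Lewis-acidic conditions. The fallback sets out from 13 and uses an allylic alcohol with titanium–tartrate control instead. The alanate 15 (from 13 through 14, as in step 6) is trapped with paraformaldehyde to give (2E,6R)-3,6,11-trimethyl-7-methylidenedodeca-2,10-dien-1-ol F4. Sharpless asymmetric epoxidation (Ti(OiPr)4, D-(−)-diethyl tartrate, t-BuOOH, 4 Å sieves, CH2Cl2, −20 °C) gives [(2R,3R)-3-[(3R)-3,8-dimethyl-4-methylidenenon-7-en-1-yl]-3-methyloxiran-2-yl]methanol F5, with the sense known from geraniol. Triflation (Tf2O, 2,6-lutidine, −78 °C) gives [(2R,3R)-3-[(3R)-3,8-dimethyl-4-methylidenenon-7-en-1-yl]-3-methyloxiran-2-yl]methyl trifluoromethanesulfonate F6. Copper-catalysed displacement with (isopropoxydimethylsilyl)methylmagnesium chloride (CuI cat., THF, −40 °C) gives {2-[(2R,3R)-3-[(3R)-3,8-dimethyl-4-methylidenenon-7-en-1-yl]-3-methyloxiran-2-yl]ethyl}(dimethyl)(propan-2-yloxy)silane F7. Tamao oxidation (H2O2, KF, KHCO3, THF/MeOH) returns 17, and the route resumes at step 8.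

Step 15. Iodide and manganese salts may open the trisubstituted epoxide, or homocoupling of the two halides may dominate. The fallback sets out from 18 and uses a preformed nucleophile in a two-electron palladium cross-coupling. Zinc insertion (I2-activated Zn dust, LiCl, THF, 40 °C) gives {2-[(2R,3R)-3-[(3R)-3,8-dimethyl-4-methylidenenon-7-en-1-yl]-3-methyloxiran-2-yl]ethyl}zinc bromide F8, which undergoes Negishi coupling with 31 (PdCl2(dppf) 5 mol%, THF, rt) and comes back to the route at 32.

**Further compounds**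
F1 | step 4 | 4,4,5,5-tetramethyl-2-[4-(trimethylsilyl)but-3-yn-1-yl]-1,3,2-dioxaborolane | C[Si](C)(C)C#CCCB1OC(C)(C)C(C)(C)O1
F2 | step 4 | (S)-1-lithioethyl N,N-diisopropylcarbamate | CC(C)N(C(C)C)C(=O)O[C@H](C)[Li]
F3 | step 4 | lithium [(1S)-1-(diisopropylcarbamoyloxy)ethyl][4-(trimethylsilyl)but-3-yn-1-yl](pinacolato)borate | [Li+].CC(C)N(C(C)C)C(=O)O[C@H](C)[B-]1(CCC#C[Si](C)(C)C)OC(C)(C)C(C)(C)O1
F4 | step 7 | (2E,6R)-3,6,11-trimethyl-7-methylidenedodeca-2,10-dien-1-ol | C=C(CCC=C(C)C)[C@H](C)CC/C(C)=C/CO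
F5 | step 7 | [(2R,3R)-3-[(3R)-3,8-dimethyl-4-methylidenenon-7-en-1-yl]-3-methyloxiran-2-yl]methanol | C=C(CCC=C(C)C)[C@H](C)CC[C@@]1(C)O[C@@H]1CO
F6 | step 7 | [(2R,3R)-3-[(3R)-3,8-dimethyl-4-methylidenenon-7-en-1-yl]-3-methyloxiran-2-yl]methyl trifluoromethanesulfonate | C=C(CCC=C(C)C)[C@H](C)CC[C@@]1(C)O[C@@H]1COS(=O)(=O)C(F)(F)F
F7 | step 7 | {2-[(2R,3R)-3-[(3R)-3,8-dimethyl-4-methylidenenon-7-en-1-yl]-3-methyloxiran-2-yl]ethyl}(dimethyl)(propan-2-yloxy)silane | C=C(CCC=C(C)C)[C@H](C)CC[C@@]1(C)O[C@@H]1CC[Si](C)(C)OC(C)C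
F8 | step 15 | {2-[(2R,3R)-3-[(3R)-3,8-dimethyl-4-methylidenenon-7-en-1-yl]-3-methyloxiran-2-yl]ethyl}zinc bromide | C=C(CCC=C(C)C)[C@H](C)CC[C@@]1(C)O[C@@H]1CC[Zn]Br
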